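The data come from a simulation from invented constants; noise was put on by code.

- theta: starting material 0.20 M; second substrate 2 equiv; free catalyst 0.1 mol%; impurity 0.23 mM; the very flask that is asked about, followed so far
- flask: starting material 0.20 M; second substrate 2.00 equiv; free catalyst 0.1 mol%; impurity 0.23 mM

theta run (percent of the starting material charged)

| time / min | target / % |
|---|---|
| 15.0 | 2.1 |
| 30.0 | 4.3 |
| 50.0 | 5.5 |
| 60.0 | 6.5 |
| 80.0 | 7.2 |
| 90.0 | 8.0 |
| 120 | 9.0 |

(standard deviation of a reading: 0.3 percentage points)

- apparent order in free catalyst when 20% of the starting material are converted (percent change of the rate of making target for one percent more free catalyst charged)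
- apparent order in second substrate when 20% of the starting material are converted (percent change of the rate of making target for one percent more second substrate charged)

Of the starting material charged to this flask, 91.0% is still not in target after 120 min. We keep the books on it, because it is the limiting reagent against 2.00 equiv of second substrate.

1. The first entry is target, 9.0% of the charge, or 90.0 turns per catalyst charged.
2. The second entry is whatever sits on the catalyst, whose whole charge is 0.1 mol%.
3. The unread entry is the rest, 90.9%, either unreacted or gone where no reading looks.
4. Target slows, so we define the working life of the catalyst as the time needed at the opening pace, 2.1% in 15.0 min, to make the target read at 120 min: 64.3 min. It is a reading, with the scatter of the readings, and we take the rate to fall as exp(−t/life).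
5. Well inside that life, we expect the rate to follow the catalyst charge, so the order in catalyst is 1.
6. Far beyond it, impurity at 0.115% of the charge exceeds the catalyst. If impurity is a poison, extra charge counts more than in proportion, and the order rises above 1.
7. To join the ends we must date 20% conversion. At 120 min target stands below that mark, and the unread entry is not followed, so the readings do not date it. We bet on the early end, with an order near 1 in catalyst, and give no number for second substrate.

The forecast parts from this bet, placing the flask where “only residual free catalyst would be working”, with 2.3 in catalyst and 1.2 in second substrate.

The flask gives 1.0 in free catalyst and −0.14 in second substrate.

    starting material + free catalyst ⇌ catalyst intermediate A (K = 49.0 /M, k = 77.0 /M/min)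
    catalyst intermediate A → free catalyst + target (k = 2.60 /min)
    second substrate + free catalyst ⇌ catalyst intermediate B (K = 2.10 /M, k = 800 /M/min)
    catalyst intermediate B → free catalyst + second product (k = 13.0 /min)
    free catalyst + impurity → spent catalyst (k = 310 /M/min)
    2 starting material → homo dimer (k = 0.0400 /M/min)

This flask reaches 20% conversion after 0.232 h, which is 0.216 of the working life. Carried forward, the working life puts the rate of this flask at 70 percent conversion, after 2.09 h, at 0.177 of the rate at 20% conversion, and the flask gives 0.19.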